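## Retrosynthetic overview
- The target comes from one O-acetylation of the atromentin dianion. Both phenols are masked as acid-labile 2-methoxyprop-2-yl (MOP) ketals, which fall off in the acidic quench.
- The quinone core comes from head-to-tail union of two identical arylpyruvate units. This forms two C(aryl-bearing)–C(acyl) bonds and uses no aryl–quinone cross-coupling.
- Each unit is used as a 5-arylidene-2,2-dimethyl-1,3-dioxolan-4-one. The ketone is masked as an enol ether, the acyl carbon is activated, and acetone is the traceless leaving group.
- Ring order: a temporary dioxolanone forms in step 1. In the single flask of step 2 a pyran-2,5-dione ring closes first, then the quinone carbocycle.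
- The monomer comes from 4-hydroxyphenylpyruvic acid and 2-methoxypropene.

Assumption: the target has no stereocentre and no stereogenic double bond, so it is a single achiral compound and there is no enantiomer to select.

Abbreviation: Ar* = 4-(2-methoxypropan-2-yloxy)phenyl.

## Route

Step 1
Reactants: 1 4-hydroxyphenylpyruvic acid (the solid is largely the Z-enol); 2 2-methoxypropene
Product: 3 (5Z)-5-{[4-(2-methoxypropan-2-yloxy)phenyl]methylidene}-2,2-dimethyl-1,3-dioxolan-4-one
Conditions: 2 (5 equiv), PPTS (2 mol %), THF, 0 °C to rt, 3 h; Et3N quench; crystallise in the presence of a trace of Et3N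
Reagents that add atoms: 2-methoxypropene, C=C(C)OC
Why: This is acid-catalysed O–H addition to an enol ether followed by intramolecular transketalisation (dioxolanone formation as for α-hydroxy acids, MOP ether formation at the phenol); the carboxyl/enol-OH pair of the enolic acid behaves like an α-hydroxy acid, the conjugated Z-arylidene lactone is the thermodynamic product, and no stereocentre is created.

Step 2
Reactants: 3 (two molecules per product); 4 sodium methoxide
Product: 8 disodium 2,5-bis[4-(2-methoxypropan-2-yloxy)phenyl]-3,6-dioxocyclohexa-1,4-diene-1,4-diolate, via sodium enolate 5 (not isolated), via triketo ester salt 6 (not isolated), via pyrandione salt 7 (not isolated)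
Conditions: solid NaOMe (0.5 equiv per 3), THF, 0 °C to rt, 2 h; then NaOMe (0.6 equiv per 3), MeOH (10 vol %), 60 °C, 4 h; filter the precipitated salt under N2
Reagents that add atoms: sodium methoxide, [Na+].[O-]C
Why: Proposed new method: the first half-equivalent of methoxide opens half of 3 with loss of acetone to give the ketone-free enolate 5, which meets the remaining 3 only as an acyl donor whose own ketone is masked, so Claisen acylation (the known reaction of 5-ylidene-1,3-dioxolan-4-ones with ester enolates) should outrun the aldol/lactonisation that normally diverts arylpyruvates; the adduct 6 closes through oxygen to the pyran-2,5-dione 7 (first new six-membered ring, also reached if the first acylation goes on oxygen), the second charge of methoxide reopens that enol lactone, and the freed benzylic enolate closes on the ester carbon (Dieckmann condensation, the known methoxide-induced ylidene-lactone to cyclic 1,3-dione rearrangement, second new six-membered ring); the doubly vinylogous carboxylate 8 is the thermodynamic sink and precipitates, the MOP ketals are inert to base, and no stereocentre is formed.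

Step 3
Reactants: 8; 9 acetic anhydride
Product: 11 2-acetoxy-5-hydroxy-3,6-bis(4-hydroxyphenyl)-1,4-benzoquinone (target), via sodium monoacetate salt 10 (not isolated)
Conditions: Ac2O (2 equiv), DMF, 0 °C, 1 h; then pour into 0.5 M aq HCl–THF, 0 °C, 20 min; extract with EtOAc; crystallise with no base and no alcohol
Reagents that add atoms: acetic anhydride, CC(=O)OC(C)=O
Why: This is O-acylation of a vinylogous carboxylate followed by acetal hydrolysis; the dianion is acetylated readily, whereas monoanion 10 is a much weaker base than acetate, so a second acetyl transfer from Ac2O is uphill and is reversed by acetate, the phenols stay masked while acyl donor and base are present, all four quinone oxygens of 8 are equivalent so only one monoacetate can form, the cold dilute acid removes both MOP ketals within minutes without cleaving the enol acetate, and no stereocentre is involved.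

## Compound list
1 | 4-hydroxyphenylpyruvic acid | O=C(O)C(=O)Cc1ccc(O)cc1 | starting material
2 | 2-methoxypropene | C=C(C)OC | starting material
3 | (5Z)-5-{[4-(2-methoxypropan-2-yloxy)phenyl]methylidene}-2,2-dimethyl-1,3-dioxolan-4-one | COC(C)(C)Oc1ccc(/C=C2\OC(C)(C)OC2=O)cc1 | intermediate
4 | sodium methoxide | [Na+].[O-]C | starting material
5 | sodium enolate of methyl 3-Ar*-2-oxopropanoate (drawn as the C-centred resonance form; not isolated) | COC(=O)C(=O)[CH-]c1ccc(OC(C)(C)OC)cc1.[Na+] | intermediate
6 | sodium salt of methyl 3,6-bis(Ar*)-2,4,5-trioxohexanoate (drawn as the C-3-centred resonance form; not isolated) | COC(=O)C(=O)[C-](c1ccc(OC(C)(C)OC)cc1)C(=O)C(=O)Cc1ccc(OC(C)(C)OC)cc1.[Na+] | intermediate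
7 | sodium (6Z)-4-Ar*-6-(Ar*-methylidene)-2,5-dioxo-5,6-dihydro-2H-pyran-3-olate (not isolated) | O=C1O/C(=C\c2ccc(OC(C)(C)OC)cc2)C(=O)C(c2ccc(OC(C)(C)OC)cc2)=C1[O-].[Na+] | intermediate
8 | disodium 2,5-bis(Ar*)-3,6-dioxocyclohexa-1,4-diene-1,4-diolate | [Na+].[Na+].[O-]C1=C(c2ccc(OC(C)(C)OC)cc2)C(=O)C([O-])=C(c2ccc(OC(C)(C)OC)cc2)C1=O | intermediate
9 | acetic anhydride | CC(=O)OC(C)=O | starting material
10 | sodium 4-acetoxy-2,5-bis(Ar*)-3,6-dioxocyclohexa-1,4-dien-1-olate (not isolated) | [Na+].CC(=O)OC1=C(c2ccc(OC(C)(C)OC)cc2)C(=O)C([O-])=C(c2ccc(OC(C)(C)OC)cc2)C1=O | intermediate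
11 | 2-acetoxy-5-hydroxy-3,6-bis(4-hydroxyphenyl)-1,4-benzoquinone | CC(=O)OC1=C(c2ccc(O)cc2)C(=O)C(O)=C(c2ccc(O)cc2)C1=O | target

## Step count and risks
Total step count: 3. Longest linear sequence: 3 (1 → 3 → 8 → 11).

**Highest risk: the dimerisation in step 2.**
- Failure modes:
  - Methoxide may consume all of 3 before enolate 5 is acylated.
  - Open O-acyl oligomers may build up.
  - Neutral keto ester may leak into the aldol-lactone manifold.
- Fallback idea: the two halves are first tied together by O-acylation, so that only intramolecular acyl shifts remain.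
- It sets out from 3.
  - Saponification with NaOH (1 equiv, THF–H2O, 0 °C) gives sodium 3-[4-(2-methoxypropan-2-yloxy)phenyl]-2-oxopropanoate F2.
  - Pivaloyl chloride in THF at −20 °C converts this into 2,2-dimethylpropanoic 3-[4-(2-methoxypropan-2-yloxy)phenyl]-2-oxopropanoic anhydride F3.
  - Slow addition of the anhydride to Et3N and catalytic DMAP at high dilution gives the lactide-type cyclodimer (3Z,6Z)-3,6-bis{[4-(2-methoxypropan-2-yloxy)phenyl]methylidene}-1,4-dioxane-2,5-dione F4.
  - NaOMe (2 equiv, THF, 0 to 60 °C) then drives two successive O-to-C acyl shifts.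
- It comes back to the route at 8.

**Second risk: the mono-acetylation and unmasking in step 3.**
- Failure modes:
  - The acyl-transfer equilibrium may stop short of completion.
  - Acetyl may be lost or scrambled during the quench.
- Fallback idea: overshoot, then trim back under charge control.
- It sets out from 8.
  - Acetyl chloride (2.2 equiv, THF, 0 °C) gives the neutral, isolable 2,5-diacetoxy-3,6-bis[4-(2-methoxypropan-2-yloxy)phenyl]-1,4-benzoquinone F5.
  - NaOMe (1.0 equiv, THF, −78 °C) removes one acetyl group; the negative charge that appears shields the second.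
- It comes back at 10, which is quenched with cold dilute HCl exactly as in the main route to give 11.

**Third risk: the double-duty ketalisation in step 1.**
- Failure modes:
  - The sequence may stall at the MOP ester or dimethyl ketal stage.
  - The aryl MOP ether may be lost on isolation.
- Fallback idea: separate the two jobs and close the ring by direct dehydrative ketalisation of the enol acid with acetone itself.
- It sets out from 1.
  - Acetone (as solvent) with BF3·OEt2 at 0 °C gives (5Z)-5-[(4-hydroxyphenyl)methylidene]-2,2-dimethyl-1,3-dioxolan-4-one F1, which can be crystallised.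
  - The phenol alone is then capped with 2 and PPTS.
- It comes back at 3.

## Further compounds
F1 | step 1 | (5Z)-5-[(4-hydroxyphenyl)methylidene]-2,2-dimethyl-1,3-dioxolan-4-one | Oc1ccc(/C=C2\OC(C)(C)OC2=O)cc1
F2 | step 2 | sodium 3-[4-(2-methoxypropan-2-yloxy)phenyl]-2-oxopropanoate | [Na+].[O-]C(=O)C(=O)Cc1ccc(OC(C)(C)OC)cc1
F3 | step 2 | 2,2-dimethylpropanoic 3-[4-(2-methoxypropan-2-yloxy)phenyl]-2-oxopropanoic anhydride | CC(C)(C)C(=O)OC(=O)C(=O)Cc1ccc(OC(C)(C)OC)cc1
F4 | step 2 | (3Z,6Z)-3,6-bis{[4-(2-methoxypropan-2-yloxy)phenyl]methylidene}-1,4-dioxane-2,5-dione | O=C1O/C(=C\c2ccc(OC(C)(C)OC)cc2)C(=O)O/C1=C\c3ccc(OC(C)(C)OC)cc3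
F5 | step 3 | 2,5-diacetoxy-3,6-bis[4-(2-methoxypropan-2-yloxy)phenyl]-1,4-benzoquinone | CC(=O)OC1=C(c2ccc(OC(C)(C)OC)cc2)C(=O)C(OC(C)=O)=C(c2ccc(OC(C)(C)OC)cc2)C1=O
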